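**Plan**
- Retrosynthesis: remove the malonate (O15) and the angelate (O18), take C8–OH back to the 8(17)-alkene, return the axial C4 methyl to an ester and C1 to a ketone, then cut C2–C3 and C5–C10 of this 1-oxo ester to reach the open-chain keto allylic bromide 25.
- Enabling feature: in ring A, C1 lies between C2 and C10, and the quaternary C4 (which carries the oxidised C18 branch) lies between C3 and C5. A C1 ketone makes C2/C10 nucleophilic, a C4 acrylate with an allylic leaving group makes C5/C3 electrophilic, and C5–C10 is also the bond shared with ring B.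
- Forward: (S)-citronellol gives the C9 aldehyde and enoate; a rhodium-catalysed alkenyl conjugate addition joins the C5–C8/C17 fragment; methylation, methyl ketone formation and a Baylis–Hillman/bromide sequence follow; one base-mediated SN2′/Michael cascade then closes ring B and ring A.
- Stereochemistry: C13 from citronellol; C9 by catalyst control; C5 and C10 from C9 in the cascade; C4 by equatorial alkylation of the ester enolate; C8 by equatorial trapping of the tertiary radical.
- Helpers: the C1 ketone and the C19 ester oxygen are removed together (LiAlH4, oxidation, Wolff–Kishner); triisopropylsilyl (O15) and benzyl (O18) order the two acylations.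

Key step: step 12

Remark: labdane atom numbers are used for positions; C10 in 16–25 and the carbinol carbon of 23 are carried as epimer mixtures because both become trigonal by step 12, and the C4 hydrogen epimer of 27 is likewise erased in step 13.

Step 1
Reactants: 1 (S)-citronellol; 2 triisopropylsilyl chloride
Product: 3 (S)-triisopropyl[(3,7-dimethyloct-6-en-1-yl)oxy]silane
Conditions: imidazole, DMF, 23 °C
Reagents that add atoms: triisopropylsilyl chloride 2, CC(C)[Si](Cl)(C(C)C)C(C)C
Why: Standard silylation of a primary alcohol gives an ether that should survive every basic, reducing and oxidising step up to step 20 and leaves the C13 centre untouched.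

Step 2
Reactants: 3 (S)-triisopropyl[(3,7-dimethyloct-6-en-1-yl)oxy]silane; 4 ozone
Product: 6 (4S)-4-methyl-6-(triisopropylsilyloxy)hexanal, via secondary ozonide 5 (not isolated)
Conditions: O3, CH2Cl2, −78 °C; then PPh3, −78 → 23 °C
Reagents that add atoms: ozone 4, [O-][O+]=O
Why: Ozonolysis with reductive work-up cleaves the trisubstituted alkene to the aldehyde whose carbonyl carbon becomes C9, without touching the remote stereocentre.

Step 3
Reactants: 6 (4S)-4-methyl-6-(triisopropylsilyloxy)hexanal; 7 methyl (triphenylphosphoranylidene)acetate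
Product: 8 methyl (2E,6S)-6-methyl-8-(triisopropylsilyloxy)oct-2-enoate
Conditions: CH2Cl2, 23 °C
Reagents that add atoms: methyl (triphenylphosphoranylidene)acetate 7, COC(=O)C=P(c1ccccc1)(c1ccccc1)c1ccccc1
Why: Wittig olefination with a stabilised ylide should give the (E)-enoate (C10, C1) needed as acceptor in step 5.

Step 4
Reactants: 9 tert-butyldimethyl(pent-4-yn-1-yloxy)silane; 10 2-methoxy-4,4,5,5-tetramethyl-1,3,2-dioxaborolane
Product: 12 tert-butyldimethyl{[4-(4,4,5,5-tetramethyl-1,3,2-dioxaborolan-2-yl)pent-4-en-1-yl]oxy}silane, via alkenylalane 11 (not isolated)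
Conditions: NiCl2(dppp) (3 mol %), i-Bu2AlH, THF, 0 → 23 °C; then 10, 0 → 80 °C
Reagents that add atoms: 2-methoxy-4,4,5,5-tetramethyl-1,3,2-dioxaborolane 10, COB1OC(C)(C)C(C)(C)O1
Why: Nickel-catalysed Markovnikov hydroalumination of the terminal alkyne (the dppp ligand places aluminium on the internal carbon) followed by aluminium-to-boron exchange should give the 2-boryl-1-alkene that carries C8, C17 and C5–C7.

Step 5
Reactants: 8 methyl (2E,6S)-6-methyl-8-(triisopropylsilyloxy)oct-2-enoate; 12 tert-butyldimethyl{[4-(4,4,5,5-tetramethyl-1,3,2-dioxaborolan-2-yl)pent-4-en-1-yl]oxy}silane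
Product: 13 methyl (3S)-7-(tert-butyldimethylsilyloxy)-4-methylidene-3-[(3S)-3-methyl-5-(triisopropylsilyloxy)pentyl]heptanoate
Conditions: [Rh(OH)((R)-BINAP)]2 (3 mol % Rh), KOH (0.3 equiv), dioxane/H2O 10:1, 50 °C
Reagents that add atoms: none
Why: Hayashi–Miyaura conjugate addition of the alkenyl boronate to the (E)-enoate, in which the (R)-ligand should, by the accepted facial model for BINAP–rhodium catalysts, deliver the alkenyl group to the 2-Re (3-Si) face of 8 and so set C9 as (S) under catalyst control, the remote C13 centre having no influence.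

Step 6
Reactants: 13 methyl (3S)-7-(tert-butyldimethylsilyloxy)-4-methylidene-3-[(3S)-3-methyl-5-(triisopropylsilyloxy)pentyl]heptanoate; 14 iodomethane
Product: 16 methyl (2RS,3S)-7-(tert-butyldimethylsilyloxy)-2-methyl-4-methylidene-3-[(3S)-3-methyl-5-(triisopropylsilyloxy)pentyl]heptanoate, via lithium enolate 15 (not isolated)
Conditions: LiN(i-Pr)2, THF, −78 °C; then MeI, −78 → −20 °C
Reagents that add atoms: iodomethane 14, CI
Why: Kinetic ester enolate alkylation installs the C20 methyl at the only α-position, and the new C10 centre may form as an epimer mixture because it is planarised again in step 12.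

Step 7
Reactants: 16 methyl (2RS,3S)-7-(tert-butyldimethylsilyloxy)-2-methyl-4-methylidene-3-[(3S)-3-methyl-5-(triisopropylsilyloxy)pentyl]heptanoate; 17 (trimethylsilyl)methyllithium
Product: 19 (3RS,4S)-8-(tert-butyldimethylsilyloxy)-3-methyl-5-methylidene-4-[(3S)-3-methyl-5-(triisopropylsilyloxy)pentyl]octan-2-one, via lithium silyl-enolate 18 (not isolated)
Conditions: Me3SiCH2Li (2.5 equiv), pentane/THF, 0 → 23 °C; then MeOH, 23 °C
Reagents that add atoms: (trimethylsilyl)methyllithium 17, [Li]C[Si](C)(C)C
Why: Addition of the silylmethyllithium to the ester gives an α-silyl ketone that is enolised in situ (which blocks over-addition) and is desilylated on methanolysis, a known one-flask ester-to-methyl-ketone conversion that supplies C2.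

Step 8
Reactants: 19 (3RS,4S)-8-(tert-butyldimethylsilyloxy)-3-methyl-5-methylidene-4-[(3S)-3-methyl-5-(triisopropylsilyloxy)pentyl]octan-2-one
Product: 20 (3RS,4S)-8-hydroxy-3-methyl-5-methylidene-4-[(3S)-3-methyl-5-(triisopropylsilyloxy)pentyl]octan-2-one
Conditions: HF·pyridine, pyridine, THF, 0 °C
Reagents that add atoms: none
Why: Buffered fluoride should cleave the primary tert-butyldimethylsilyl ether much faster than the bulkier primary triisopropylsilyl ether, unveiling only the C5 hydroxyl.

Step 9
Reactants: 20 (3RS,4S)-8-hydroxy-3-methyl-5-methylidene-4-[(3S)-3-methyl-5-(triisopropylsilyloxy)pentyl]octan-2-one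
Product: 21 (5S,6RS)-6-methyl-4-methylidene-5-[(3S)-3-methyl-5-(triisopropylsilyloxy)pentyl]-7-oxooctanal
Conditions: Dess–Martin periodinane, NaHCO3, CH2Cl2, 0 → 23 °C
Reagents that add atoms: none
Why: Dess–Martin oxidation gives the C5 aldehyde under non-basic conditions, so the keto aldehyde should not undergo aldol reactions.

Step 10
Reactants: 21 (5S,6RS)-6-methyl-4-methylidene-5-[(3S)-3-methyl-5-(triisopropylsilyloxy)pentyl]-7-oxooctanal; 22 methyl acrylate
Product: 23 methyl (3RS,7S,8RS)-3-hydroxy-8-methyl-2,6-dimethylidene-7-[(3S)-3-methyl-5-(triisopropylsilyloxy)pentyl]-9-oxodecanoate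
Conditions: DABCO (1 equiv), methyl acrylate (neat, excess), 23 °C
Reagents that add atoms: methyl acrylate 22, C=CC(=O)OC
Why: Morita–Baylis–Hillman reaction of the aldehyde (far more electrophilic than the α-branched ketone) installs C3, C4 and the C19 ester carbon, and the carbinol centre may form unselectively because it is erased in step 11.

Step 11
Reactants: 23 methyl (3RS,7S,8RS)-3-hydroxy-8-methyl-2,6-dimethylidene-7-[(3S)-3-methyl-5-(triisopropylsilyloxy)pentyl]-9-oxodecanoate; 24 N-bromosuccinimide
Product: 25 methyl (2Z,7S,8RS)-2-(bromomethyl)-8-methyl-6-methylidene-7-[(3S)-3-methyl-5-(triisopropylsilyloxy)pentyl]-9-oxodec-2-enoate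
Conditions: NBS, Me2S, CH2Cl2, 0 → 23 °C
Reagents that add atoms: N-bromosuccinimide 24, O=C1CCC(=O)N1Br
Why: Activation of the allylic alcohol as its alkoxysulfonium salt and SN2′ entry of bromide should give the rearranged (Z)-2-(bromomethyl)enoate, a standard transformation of Baylis–Hillman alcohols that leaves the ketone and the silyl ether untouched.

Step 12
Reactants: 25 methyl (2Z,7S,8RS)-2-(bromomethyl)-8-methyl-6-methylidene-7-[(3S)-3-methyl-5-(triisopropylsilyloxy)pentyl]-9-oxodec-2-enoate
Product: 27 trans-fused bicyclic keto ester (C1 ketone, C4 equatorial CO2Me, C8 exocyclic methylene, H-5 and H-9 anti to the C10 methyl), via monocyclic acrylate 26 (not isolated)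
Conditions: KOt-Bu (2.2 equiv), THF/t-BuOH 10:1, slow addition of 25 to 0.005 M, −20 → 23 °C; then aq NH4Cl
Reagents that add atoms: none
Why: Proposed new method: under equilibrating KOt-Bu the ketone is enolised toward both C2 and C10, but only the C10 enolate can reach C5 through a six-membered transition state, so it displaces bromide in an SN2′ (Michael–E1cB) step that closes ring B in the 6-exo-trig mode, forms C5–C10 and unmasks a new acrylate (26), whose terminal carbon C3 is then attacked by the C2 enolate of the remaining methyl ketone in a 6-endo-trig Michael addition that closes ring A and forms C2–C3. The closest known reaction type is the α,α′-annulation of ketone enolates or enamines with 2-(halomethyl)acrylates (SN2′ then Michael), here run with the first C–C bond formed intramolecularly so that both rings arise from an open chain. C10 and C5 are set in the first closure by the C9 stereocentre, because in the chair-like transition state the C9 side chain, the enolate arm (C1) and the acceptor arm (C4) should all sit equatorial, which places the C20 methyl axial and H-5 anti to it, so that the second closure can only give the trans-decalin of the target. C4 is protonated under thermodynamic control (equatorial ester expected) and is planarised again in step 13. The step needs regioselection between the two enolates and suppression of intermolecular alkylation, and ring size (the C2 enolate could only close eight- or ten-membered rings) together with high dilution and reversible proton transfer through t-BuOH should secure both.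

Step 13
Reactants: 27 trans-fused bicyclic keto ester; 28 benzyl chloromethyl ether
Product: 30 C4-quaternary keto ester (as 27, with CH2OBn equatorial and anti to the C10 methyl, CO2Me axial and syn to it), via dilithium bis-enolate 29 (not isolated)
Conditions: LiN(i-Pr)2 (2.3 equiv), THF, −78 → −40 °C; then ClCH2OCH2Ph (1.05 equiv), −78 °C
Reagents that add atoms: benzyl chloromethyl ether 28, ClCOCc1ccccc1
Why: Two equivalents of amide base turn the ketone into its C2 enolate (self-protection) and the ester into the C4 enolate, and the more reactive ester enolate should be alkylated from the face anti to the axial C10 methyl (equatorial attack), giving the C4 quaternary centre with the C18 oxymethyl equatorial and the future methyl carbon C19 axial.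

Step 14
Reactants: 30 C4-quaternary keto ester; 31 dioxygen
Product: 32 8-hydroxy keto ester (as 30, with C8 carrying an equatorial OH anti to the C10 methyl and an axial CH3)
Conditions: Co(acac)2 (20 mol %), PhSiH3, O2 (1 atm), THF/i-PrOH, 23 °C
Reagents that add atoms: dioxygen 31, O=O
Why: Mukaiyama hydration delivers a hydrogen atom to C17 of the 1,1-disubstituted alkene and the tertiary C8 radical should be trapped by O2 from the face opposite to the syn-axial C10 methyl, giving the equatorial hydroxyl and axial methyl of the target.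

Step 15
Reactants: 32 8-hydroxy keto ester
Product: 33 triol (C1 secondary OH as epimer mixture, axial C19 CH2OH, tertiary C8 OH; benzyl and triisopropylsilyl ethers intact)
Conditions: LiAlH4, THF, 0 → 40 °C
Reagents that add atoms: none
Why: LiAlH4 reduces the hindered axial ester to the primary alcohol and the C1 ketone to the alcohol (configuration irrelevant), bringing both positions to the level needed for deoxygenation.

Step 16
Reactants: 33 triol
Product: 34 keto aldehyde (C1 ketone, axial C19 aldehyde, free tertiary C8 OH)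
Conditions: Dess–Martin periodinane, NaHCO3, CH2Cl2, 23 °C
Reagents that add atoms: none
Why: Dess–Martin oxidation converts the primary and secondary alcohols into the non-enolisable C19 aldehyde and the C1 ketone and cannot oxidise the tertiary alcohol.

Step 17
Reactants: 34 keto aldehyde
Product: 36 benzyl ether with C1 as CH2 and C4 carrying the axial CH3 (C8 OH, O15 silyl ether intact), via bis(N-silylhydrazone) 35 (not isolated)
Conditions: 1,2-bis(tert-butyldimethylsilyl)hydrazine, Sc(OTf)3 (1 mol %), CHCl3, 23 → 60 °C; then KOt-Bu, t-BuOH, DMSO, 23 → 100 °C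
Reagents that add atoms: none
Why: Wolff–Kishner reduction in its N-silylhydrazone variant turns the C19 aldehyde into the axial C4 methyl and the C1 ketone into CH2 in one operation, under conditions that hindered carbonyls tolerate and that touch no stereocentre.

Step 18
Reactants: 36 benzyl ether
Product: 37 diol (free neopentyl C18 OH and tertiary C8 OH, O15 triisopropylsilyl ether)
Conditions: H2 (1 atm), Pd/C, EtOAc, 23 °C
Reagents that add atoms: none
Why: Hydrogenolysis removes the benzyl group, and because no alkene remains the silyl ether and the tertiary alcohol are the only other functions and are inert.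

Step 19
Reactants: 37 diol; 38 angelic acid
Product: 40 C18 angelate (C8 OH free, O15 triisopropylsilyl ether), via mixed anhydride 39 (not isolated)
Conditions: angelic acid, 2,4,6-trichlorobenzoyl chloride, Et3N, toluene, 23 °C; then 37, toluene, 80 °C
Reagents that add atoms: angelic acid 38, C/C=C(/C)C(=O)O
Why: Yamaguchi esterification with the preformed mixed anhydride should acylate the primary alcohol and not the hindered tertiary one, and leaving out a nucleophilic catalyst should avoid Z-to-E isomerisation to the tiglate.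

Step 20
Reactants: 40 C18 angelate
Product: 41 hydroxy angelate (free C15 OH and C8 OH)
Conditions: HF·pyridine, pyridine, THF, 23 °C
Reagents that add atoms: none
Why: Buffered fluoride cleaves the triisopropylsilyl ether and should leave the conjugated ester and the tertiary alcohol intact.

Step 21
Reactants: 41 hydroxy angelate; 42 Meldrum's acid
Product: 43 target, 3-{[(13S)-18-(angeloyloxy)-8-hydroxy-ent-labdan-15-yl]oxy}-3-oxopropanoic acid, (4S,5S,8S,9S,10R,13S)
Conditions: toluene, 90 °C
Reagents that add atoms: Meldrum's acid 42, CC1(C)OC(=O)CC(=O)O1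
Why: Thermal ring-opening of Meldrum's acid by the primary alcohol with loss of acetone gives the hydrogen malonate directly, and the tertiary alcohol should not react under these neutral conditions.

**Compound list**
1 | (S)-citronellol | CC(C)=CCC[C@H](C)CCO | starting material
2 | triisopropylsilyl chloride | CC(C)[Si](Cl)(C(C)C)C(C)C | starting material
3 | (S)-triisopropyl[(3,7-dimethyloct-6-en-1-yl)oxy]silane | CC(C)=CCC[C@H](C)CCO[Si](C(C)C)(C(C)C)C(C)C | intermediate
4 | ozone | [O-][O+]=O | starting material
5 | secondary ozonide of 3, 3,3-dimethyl-5-[(3S)-3-methyl-5-(triisopropylsilyloxy)pentyl]-1,2,4-trioxolane | CC1(C)OOC(CC[C@H](C)CCO[Si](C(C)C)(C(C)C)C(C)C)O1 | intermediate (not isolated)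
6 | (4S)-4-methyl-6-(triisopropylsilyloxy)hexanal | O=CCC[C@H](C)CCO[Si](C(C)C)(C(C)C)C(C)C | intermediate
7 | methyl (triphenylphosphoranylidene)acetate | COC(=O)C=P(c1ccccc1)(c1ccccc1)c1ccccc1 | starting material
8 | methyl (2E,6S)-6-methyl-8-(triisopropylsilyloxy)oct-2-enoate | COC(=O)/C=C/CC[C@H](C)CCO[Si](C(C)C)(C(C)C)C(C)C | intermediate
9 | tert-butyldimethyl(pent-4-yn-1-yloxy)silane | C#CCCCO[Si](C)(C)C(C)(C)C | starting material
10 | 2-methoxy-4,4,5,5-tetramethyl-1,3,2-dioxaborolane | COB1OC(C)(C)C(C)(C)O1 | starting material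
11 | diisobutyl[5-(tert-butyldimethylsilyloxy)pent-1-en-2-yl]alane | C=C([Al](CC(C)C)CC(C)C)CCCO[Si](C)(C)C(C)(C)C | intermediate (not isolated)
12 | tert-butyldimethyl{[4-(4,4,5,5-tetramethyl-1,3,2-dioxaborolan-2-yl)pent-4-en-1-yl]oxy}silane | C=C(B1OC(C)(C)C(C)(C)O1)CCCO[Si](C)(C)C(C)(C)C | intermediate
13 | methyl (3S)-7-(tert-butyldimethylsilyloxy)-4-methylidene-3-[(3S)-3-methyl-5-(triisopropylsilyloxy)pentyl]heptanoate | COC(=O)C[C@H](CC[C@H](C)CCO[Si](C(C)C)(C(C)C)C(C)C)C(=C)CCCO[Si](C)(C)C(C)(C)C | intermediate
14 | iodomethane | CI | starting material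
15 | lithium enolate of 13 | COC(O[Li])=C[C@H](CC[C@H](C)CCO[Si](C(C)C)(C(C)C)C(C)C)C(=C)CCCO[Si](C)(C)C(C)(C)C | intermediate (not isolated)
16 | methyl (2RS,3S)-7-(tert-butyldimethylsilyloxy)-2-methyl-4-methylidene-3-[(3S)-3-methyl-5-(triisopropylsilyloxy)pentyl]heptanoate (C2 epimers) | COC(=O)C(C)[C@H](CC[C@H](C)CCO[Si](C(C)C)(C(C)C)C(C)C)C(=C)CCCO[Si](C)(C)C(C)(C)C | intermediate
17 | (trimethylsilyl)methyllithium | [Li]C[Si](C)(C)C | starting material
18 | lithium enolate of the α-(trimethylsilyl)methyl ketone derived from 16 | C[Si](C)(C)C=C(O[Li])C(C)[C@H](CC[C@H](C)CCO[Si](C(C)C)(C(C)C)C(C)C)C(=C)CCCO[Si](C)(C)C(C)(C)C | intermediate (not isolated)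
19 | (3RS,4S)-8-(tert-butyldimethylsilyloxy)-3-methyl-5-methylidene-4-[(3S)-3-methyl-5-(triisopropylsilyloxy)pentyl]octan-2-one | CC(=O)C(C)[C@H](CC[C@H](C)CCO[Si](C(C)C)(C(C)C)C(C)C)C(=C)CCCO[Si](C)(C)C(C)(C)C | intermediate
20 | (3RS,4S)-8-hydroxy-3-methyl-5-methylidene-4-[(3S)-3-methyl-5-(triisopropylsilyloxy)pentyl]octan-2-one | CC(=O)C(C)[C@H](CC[C@H](C)CCO[Si](C(C)C)(C(C)C)C(C)C)C(=C)CCCO | intermediate
21 | (5S,6RS)-6-methyl-4-methylidene-5-[(3S)-3-methyl-5-(triisopropylsilyloxy)pentyl]-7-oxooctanal | CC(=O)C(C)[C@H](CC[C@H](C)CCO[Si](C(C)C)(C(C)C)C(C)C)C(=C)CCC=O | intermediate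
22 | methyl acrylate | C=CC(=O)OC | starting material
23 | methyl (3RS,7S,8RS)-3-hydroxy-8-methyl-2,6-dimethylidene-7-[(3S)-3-methyl-5-(triisopropylsilyloxy)pentyl]-9-oxodecanoate | CC(=O)C(C)[C@H](CC[C@H](C)CCO[Si](C(C)C)(C(C)C)C(C)C)C(=C)CCC(O)C(=C)C(=O)OC | intermediate
24 | N-bromosuccinimide | O=C1CCC(=O)N1Br | starting material
25 | methyl (2Z,7S,8RS)-2-(bromomethyl)-8-methyl-6-methylidene-7-[(3S)-3-methyl-5-(triisopropylsilyloxy)pentyl]-9-oxodec-2-enoate | CC(=O)C(C)[C@H](CC[C@H](C)CCO[Si](C(C)C)(C(C)C)C(C)C)C(=C)CC/C=C(\CBr)C(=O)OC | intermediate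
26 | methyl 2-{2-acetyl-2-methyl-4-methylidene-3-[(3S)-3-methyl-5-(triisopropylsilyloxy)pentyl]cyclohexyl}prop-2-enoate (ring B; acetyl, acrylate unit and side chain equatorial, CH3 axial) | CC(=O)[C@]1(C)[C@@H](C(=C)C(=O)OC)CCC(=C)[C@H]1CC[C@H](C)CCO[Si](C(C)C)(C(C)C)C(C)C | intermediate (not isolated)
27 | methyl 4a-methyl-6-methylidene-5-[(3S)-3-methyl-5-(triisopropylsilyloxy)pentyl]-4-oxodecahydronaphthalene-1-carboxylate (trans-decalin; labdane C1 ketone, C4 equatorial ester, H-5 and H-9 anti to CH3-20) | COC(=O)[C@H]1CCC(=O)[C@]2(C)[C@@H]1CCC(=C)[C@H]2CC[C@H](C)CCO[Si](C(C)C)(C(C)C)C(C)C | intermediate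
28 | benzyl chloromethyl ether | ClCOCc1ccccc1 | starting material
29 | dilithium bis-enolate of 27 (C1–C2 ketone enolate and C4 ester enolate) | COC(O[Li])=C1CC=C(O[Li])[C@]2(C)[C@@H]1CCC(=C)[C@H]2CC[C@H](C)CCO[Si](C(C)C)(C(C)C)C(C)C | intermediate (not isolated)
30 | C4-quaternary keto ester (as 27; C4 bears equatorial CH2OBn anti to CH3-20 and axial CO2Me) | COC(=O)[C@]1(COCc3ccccc3)CCC(=O)[C@]2(C)[C@@H]1CCC(=C)[C@H]2CC[C@H](C)CCO[Si](C(C)C)(C(C)C)C(C)C | intermediate
31 | dioxygen | O=O | starting material
32 | 8-hydroxy keto ester (as 30; C8 bears equatorial OH anti to CH3-20 and axial CH3) | COC(=O)[C@]1(COCc3ccccc3)CCC(=O)[C@]2(C)[C@@H]1CC[C@](C)(O)[C@H]2CC[C@H](C)CCO[Si](C(C)C)(C(C)C)C(C)C | intermediate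
33 | triol (C1 OH epimers, axial C19 CH2OH, C8 OH; C18 benzyl ether, O15 triisopropylsilyl ether) | OC[C@]1(COCc3ccccc3)CCC(O)[C@]2(C)[C@@H]1CC[C@](C)(O)[C@H]2CC[C@H](C)CCO[Si](C(C)C)(C(C)C)C(C)C | intermediate
34 | keto aldehyde (C1 ketone, axial C19 CHO, C8 OH) | O=C[C@]1(COCc3ccccc3)CCC(=O)[C@]2(C)[C@@H]1CC[C@](C)(O)[C@H]2CC[C@H](C)CCO[Si](C(C)C)(C(C)C)C(C)C | intermediate
35 | bis(N-tert-butyldimethylsilylhydrazone) of 34 | CC(C)(C)[Si](C)(C)NN=C[C@]1(COCc3ccccc3)CCC(=NN[Si](C)(C)C(C)(C)C)[C@]2(C)[C@@H]1CC[C@](C)(O)[C@H]2CC[C@H](C)CCO[Si](C(C)C)(C(C)C)C(C)C | intermediate (not isolated)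
36 | (13S)-18-(benzyloxy)-15-(triisopropylsilyloxy)-ent-labdan-8-ol (configured as the target) | c3ccccc3COC[C@@]1(C)CCC[C@]2(C)[C@@H]1CC[C@](C)(O)[C@H]2CC[C@H](C)CCO[Si](C(C)C)(C(C)C)C(C)C | intermediate
37 | (13S)-15-(triisopropylsilyloxy)-ent-labdane-8,18-diol | OC[C@@]1(C)CCC[C@]2(C)[C@@H]1CC[C@](C)(O)[C@H]2CC[C@H](C)CCO[Si](C(C)C)(C(C)C)C(C)C | intermediate
38 | angelic acid, (Z)-2-methylbut-2-enoic acid | C/C=C(/C)C(=O)O | starting material
39 | angelic 2,4,6-trichlorobenzoic anhydride | C/C=C(/C)C(=O)OC(=O)c1c(Cl)cc(Cl)cc1Cl | intermediate (not isolated)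
40 | (13S)-8-hydroxy-15-(triisopropylsilyloxy)-ent-labdan-18-yl angelate | C/C=C(/C)C(=O)OC[C@@]1(C)CCC[C@]2(C)[C@@H]1CC[C@](C)(O)[C@H]2CC[C@H](C)CCO[Si](C(C)C)(C(C)C)C(C)C | intermediate
41 | (13S)-8,15-dihydroxy-ent-labdan-18-yl angelate | C/C=C(/C)C(=O)OC[C@@]1(C)CCC[C@]2(C)[C@@H]1CC[C@](C)(O)[C@H]2CC[C@H](C)CCO | intermediate
42 | Meldrum's acid, 2,2-dimethyl-1,3-dioxane-4,6-dione | CC1(C)OC(=O)CC(=O)O1 | starting material
43 | 3-{[(13S)-18-(angeloyloxy)-8-hydroxy-ent-labdan-15-yl]oxy}-3-oxopropanoic acid, (4S,5S,8S,9S,10R,13S) | C/C=C(/C)C(=O)OC[C@@]1(C)CCC[C@]2(C)[C@@H]1CC[C@](C)(O)[C@H]2CC[C@H](C)CCOC(=O)CC(=O)O | target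

**Step count:** 21 steps in total. The longest linear sequence is 20 steps (steps 1–3 and 5–21, from (S)-citronellol); step 4 prepares the second fragment.

**Steps most likely to fail**

Step 12 (the proposed new method). The enolates may alkylate intermolecularly and oligomerise faster than the six-membered closure, the base may cause 1,4-elimination of HBr from the allylic bromide, or the first closure may show poor C5/C10 diastereocontrol. The fallback uses two separate, well-known intramolecular Michael closures and sets out from keto aldehyde 21. Wittig reaction with methyl (triphenylphosphoranylidene)acetate should give the (E)-enoate keto ester F1. KOt-Bu in THF/t-BuOH should then close ring B by 6-exo-trig Michael addition of the C10 enolate, giving the ring-B keto ester F2 with a CH2CO2Me arm on C5. Kinetic enolisation of the methyl ketone with LiN(i-Pr)2 and a Mannich reaction with dimethyl(methylidene)ammonium iodide give the β-dimethylamino ketone F3. Iodomethane converts F3 into the methiodide F4, and NaHCO3 eliminates it to the vinyl ketone F5. Catalytic KOt-Bu should then close ring A by Michael addition of the ester α-carbon (C4) to the enone terminus (C3), which returns to 27.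

Step 5. Transmetalation of the hindered 1,1-disubstituted alkenyl boronate may be slow and lose to protodeboronation, or the ester acceptor may give insufficient facial selectivity. The fallback replaces catalyst control by an oxazolidinone auxiliary and sets out from aldehyde 6 and alkenylalane 11. Horner–Wadsworth–Emmons reaction of 6 with diethyl {2-oxo-2-[(4R)-2-oxo-4-phenyl-1,3-oxazolidin-3-yl]ethyl}phosphonate (LiCl, i-Pr2NEt) gives the (E)-N-enoyl oxazolidinone F6. Quenching 11 with N-bromosuccinimide gives 2-bromo-5-(tert-butyldimethylsilyloxy)pent-1-ene F7, which is converted (t-BuLi, then MgBr2·OEt2) into the alkenylmagnesium bromide F8. CuBr·SMe2-mediated conjugate addition of F8 to F6, anti to the phenyl group of the chelated imide, should give the adduct F9 with C9 (S). MeOMgBr in MeOH cleaves the auxiliary and returns to ester 13.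

Step 13. The ketone enolate may be alkylated at oxygen or at C2 in competition with the ester enolate, or the second deprotonation may be incomplete. The fallback protects the ketone explicitly and sets out from 27. One equivalent of LiN(i-Pr)2 (the ketone α-CH2 is the more acidic site) and Me3SiCl give the trimethylsilyl enol ether F10. A second treatment with LiN(i-Pr)2 and benzyl chloromethyl ether alkylates the now unique ester enolate to give the alkylated silyl enol ether F11. Dilute aqueous HCl cleaves the enol ether and returns to 30.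

**Further compounds**
F1 | step 12 | methyl (2E,7S,8RS)-8-methyl-6-methylidene-7-[(3S)-3-methyl-5-(triisopropylsilyloxy)pentyl]-9-oxodec-2-enoate | CC(=O)C(C)[C@H](CC[C@H](C)CCO[Si](C(C)C)(C(C)C)C(C)C)C(=C)CC/C=C/C(=O)OC
F2 | step 12 | methyl 2-{2-acetyl-2-methyl-4-methylidene-3-[(3S)-3-methyl-5-(triisopropylsilyloxy)pentyl]cyclohexyl}acetate (configured as 26) | CC(=O)[C@]1(C)[C@@H](CC(=O)OC)CCC(=C)[C@H]1CC[C@H](C)CCO[Si](C(C)C)(C(C)C)C(C)C
F3 | step 12 | β-dimethylamino ketone (Mannich base of F2) | CN(C)CCC(=O)[C@]1(C)[C@@H](CC(=O)OC)CCC(=C)[C@H]1CC[C@H](C)CCO[Si](C(C)C)(C(C)C)C(C)C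
F4 | step 12 | methiodide of F3 | C[N+](C)(C)CCC(=O)[C@]1(C)[C@@H](CC(=O)OC)CCC(=C)[C@H]1CC[C@H](C)CCO[Si](C(C)C)(C(C)C)C(C)C.[I-]
F5 | step 12 | vinyl ketone (acryloyl analogue of F2) | C=CC(=O)[C@]1(C)[C@@H](CC(=O)OC)CCC(=C)[C@H]1CC[C@H](C)CCO[Si](C(C)C)(C(C)C)C(C)C
F6 | step 5 | (4R)-3-[(2E,6S)-6-methyl-8-(triisopropylsilyloxy)oct-2-enoyl]-4-phenyl-1,3-oxazolidin-2-one | O=C(/C=C/CC[C@H](C)CCO[Si](C(C)C)(C(C)C)C(C)C)N1[C@H](c2ccccc2)COC1=O
F7 | step 5 | 2-bromo-5-(tert-butyldimethylsilyloxy)pent-1-ene | C=C(Br)CCCO[Si](C)(C)C(C)(C)C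
F8 | step 5 | [5-(tert-butyldimethylsilyloxy)pent-1-en-2-yl]magnesium bromide | C=C([Mg]Br)CCCO[Si](C)(C)C(C)(C)C
F9 | step 5 | (4R)-3-{(3S)-7-(tert-butyldimethylsilyloxy)-4-methylidene-3-[(3S)-3-methyl-5-(triisopropylsilyloxy)pentyl]heptanoyl}-4-phenyl-1,3-oxazolidin-2-one | O=C(C[C@H](CC[C@H](C)CCO[Si](C(C)C)(C(C)C)C(C)C)C(=C)CCCO[Si](C)(C)C(C)(C)C)N1[C@H](c2ccccc2)COC1=O
F10 | step 13 | trimethylsilyl enol ether of 27 (C1–C2 enol ether) | COC(=O)[C@H]1CC=C(O[Si](C)(C)C)[C@]2(C)[C@@H]1CCC(=C)[C@H]2CC[C@H](C)CCO[Si](C(C)C)(C(C)C)C(C)C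
F11 | step 13 | trimethylsilyl enol ether of 30 | COC(=O)[C@]1(COCc3ccccc3)CC=C(O[Si](C)(C)C)[C@]2(C)[C@@H]1CCC(=C)[C@H]2CC[C@H](C)CCO[Si](C(C)C)(C(C)C)C(C)C
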